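Ring A of this labdane (labdane numbering) is an unfunctionalised cyclohexane whose C2–C3 ethano bridge joins the gem-dimethyl carbon C4 to C1, a methylene on quaternary C10. Ring B is therefore built first from (R)-carvone, which already holds C5 with an isopropenyl group (future C4 and its methyls) and lets a formyl group (future C1) be set on C10. One operation then stitches ring A: hydrogen-atom transfer turns the isopropenyl group into the tertiary C4 radical, which adds to vinyltriphenylphosphonium (C3–C4), and the derived ylide olefinates the aldehyde (C1–C2). Side chain and the trans-diaxial C6/C7 diester follow by enone transposition and a β-epoxide.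

Key step: step 4

Remark on the chemistry: ring A = C1–C5 and C10, ring B = C5–C10, side chain = C11–C16; β is the face of the C10 methyl, α the opposite face. Compounds 1, 7, 12 and 17 are taken as commercial. The C15 acid is carried as its tert-butyl ester from step 8 and released last.

Step 1
Reactants: 1 (R)-(−)-carvone
Product: 3 (5R)-2,6-dimethyl-5-(prop-1-en-2-yl)cyclohex-2-en-1-one (both C6 epimers), via lithium enolate 2 (not isolated)
Conditions: LiN(i-Pr)2, THF, −78 °C; MeI, −78 → 0 °C
Reagents that add atoms: iodomethane, CI; lithium diisopropylamide, [Li+].CC(C)[N-]C(C)C (lithium of intermediate 2 only)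
Why: Kinetic α′-deprotonation gives the cross-conjugated lithium enolate, whose C-methylation (enolate alkylation) installs the future C10 methyl; the new centre is planarised again in step 2, so its configuration does not matter.

Step 2
Reactants: 3 (5R)-2,6-dimethyl-5-(prop-1-en-2-yl)cyclohex-2-en-1-one
Product: 5 (5S,6R)-6-(hydroxymethyl)-2,6-dimethyl-5-(prop-1-en-2-yl)cyclohex-2-en-1-one, via lithium enolate 4 (not isolated)
Conditions: LiN(i-Pr)2, THF, −78 °C; CH2O (gas from cracked paraformaldehyde), −78 °C; AcOH quench
Reagents that add atoms: formaldehyde, C=O; lithium diisopropylamide, [Li+].CC(C)[N-]C(C)C (lithium of intermediate 4 only)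
Why: Aldol addition of the re-formed enolate to monomeric formaldehyde should occur anti to the adjacent C5 isopropenyl group (substrate control, as in alkylations of 6-alkylcarvone enolates), setting quaternary C10 with the methyl cis and the hydroxymethyl (future C1) trans to the isopropenyl group; the minor epimer would be removed by chromatography.

Step 3
Reactants: 5 (5S,6R)-6-(hydroxymethyl)-2,6-dimethyl-5-(prop-1-en-2-yl)cyclohex-2-en-1-one
Product: 6 (1R,6S)-1,3-dimethyl-2-oxo-6-(prop-1-en-2-yl)cyclohex-3-ene-1-carbaldehyde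
Conditions: Dess–Martin periodinane, CH2Cl2, 0 °C → rt
Reagents that add atoms: none
Why: Dess–Martin oxidation converts the neopentyl primary alcohol into the aldehyde under non-basic conditions, so the non-enolisable β-keto aldehyde is not exposed to retro-Claisen cleavage and no stereocentre is touched.

Step 4
Reactants: 6 (1R,6S)-1,3-dimethyl-2-oxo-6-(prop-1-en-2-yl)cyclohex-3-ene-1-carbaldehyde; 7 vinyltriphenylphosphonium bromide
Product: 10 (4aS,8aS)-2,5,5,8a-tetramethyl-4a,5,6,8a-tetrahydronaphthalen-1(4H)-one (trans-fused; ring A C1=C2 alkene; ring B C7=C8–C9=O enone), via phosphonium bromide 8 (not isolated), via ylide 9 (not isolated)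
Conditions: 7 (1.5 equiv), Fe(acac)3 (30 mol %), PhSiH3, EtOH/THF, 40 °C; then evaporation, THF, KN(SiMe3)2, −78 °C → rt, same flask
Reagents that add atoms: none
Why: Proposed new method: an iron hydride formed from Fe(acac)3 and PhSiH3 transfers a hydrogen atom to the isopropenyl CH2 (creating the second C4 methyl), the nucleophilic tertiary C4 radical adds to the terminal carbon of the cationic vinylphosphonium acceptor (C3–C4, Giese addition), reduction of the α-phosphonio radical by divalent iron and protonation give salt 8, and KN(SiMe3)2 converts 8 into ylide 9, which olefinates the C1 aldehyde intramolecularly (C1=C2, Wittig). The closest known reaction types are iron-hydride Giese/aldol radical–polar crossover annulations, photoredox radical addition to vinylphosphonium salts followed by Wittig olefination, and the anionic vinylphosphonium (Schweizer) annulation. Ring A closes in the Wittig stage by 6-exo-trig attack of ylide carbon C2 on the aldehyde carbon and collapse of the oxaphosphetane to the ring (cis) alkene, the first bond being intermolecular. No new stereocentre arises (C4 carries two methyls, C1 and C2 are sp2), and the trans ring fusion follows from the trans C5/C10 substituents set in step 2. The step needs hydrogen-atom transfer to the electron-rich 1,1-disubstituted alkene rather than to the enone, capture of the radical by 7 rather than by the enone of a second molecule, and olefination of the aldehyde rather than the C9 ketone. These are secured by alkene and acceptor polarity, by the absence of any five- or six-membered intramolecular radical trap, and because closure onto C9 would give a bridgehead alkene.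

Step 5
Reactants: 10 (4aS,8aS)-2,5,5,8a-tetramethyl-4a,5,6,8a-tetrahydronaphthalen-1(4H)-one
Product: 11 (4aS,8aS)-2,5,5,8a-tetramethyl-4a,5,6,7,8,8a-hexahydronaphthalen-1(4H)-one
Conditions: H2 (1 atm), RhCl(PPh3)3 (5 mol %), benzene, rt
Reagents that add atoms: none
Why: Homogeneous hydrogenation with RhCl(PPh3)3 reduces the cis-disubstituted C1=C2 alkene and leaves the trisubstituted conjugated C7=C8 alkene and the ketone untouched, and no stereocentre is formed.

Step 6
Reactants: 11 (4aS,8aS)-2,5,5,8a-tetramethyl-4a,5,6,7,8,8a-hexahydronaphthalen-1(4H)-one; 12 2-(2-bromoethyl)-2-methyl-1,3-dioxolane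
Product: 14 13,13-(ethylenedioxy)-14,15-dinorlabd-7-en-9-ol (5S,10S; C9 epimers), via Grignard reagent 13 (not isolated)
Conditions: 12, Mg, THF, rt; anhydrous CeCl3, THF, −78 °C; 11, −78 → 0 °C; aq. NH4Cl
Reagents that add atoms: magnesium, [Mg] (in intermediate 13 only)
Why: Cerium-promoted 1,2-addition of the Grignard reagent to the hindered C9 ketone attaches C11–C13 and C16 while suppressing reduction and enolisation; the C9 configuration does not matter because C9 becomes sp2 in step 7.

Step 7
Reactants: 14 13,13-(ethylenedioxy)-14,15-dinorlabd-7-en-9-ol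
Product: 16 14,15-dinorlabd-8-ene-7,13-dione (5S,10S), via ketal enone 15 (not isolated)
Conditions: pyridinium chlorochromate [C5H5NH][CrO3Cl], CH2Cl2, rt; filtration through silica; then 1 M HCl, THF, rt
Reagents that add atoms: pyridinium chlorochromate, [O-][Cr](=O)(=O)Cl.c1cc[nH+]cc1 (oxygen on C7); water, O (oxygen of the C13 ketone)
Why: Babler–Dauben oxidative transposition (chromate ester, allylic 1,3-shift to C7, oxidation) moves the oxygen to C7 and the alkene to C8=C9, and the acid stage unmasks the side-chain methyl ketone without touching a stereocentre.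

Step 8
Reactants: 16 14,15-dinorlabd-8-ene-7,13-dione; 17 tert-butyl (diethoxyphosphoryl)acetate
Product: 19 tert-butyl 7-oxolabda-8,13E-dien-15-oate, via phosphonate anion 18 (not isolated)
Conditions: 17, NaH, THF, 0 °C; then 16, rt → 50 °C
Reagents that add atoms: sodium hydride, [Na+].[H-] (sodium of intermediate 18 only)
Why: Horner–Wadsworth–Emmons olefination occurs only at the unhindered methyl ketone (the C7 carbonyl is conjugated and flanked by a tetrasubstituted alkene) and should favour the E-trisubstituted enoate with the bulky tert-butyl ester, the Z isomer being removed by chromatography.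

Step 9
Reactants: 19 tert-butyl 7-oxolabda-8,13E-dien-15-oate
Product: 22 tert-butyl 6α-bromo-7-oxolabda-8,13E-dien-15-oate, via lithium dienolate 20 (not isolated), via silyl dienol ether 21 (not isolated)
Conditions: LiN(SiMe3)2, Me3SiCl, THF, −78 °C; then NBS, −78 → 0 °C
Reagents that add atoms: N-bromosuccinimide, O=C1CCC(=O)N1Br; chlorotrimethylsilane, C[Si](C)(C)Cl (in intermediate 21 only); lithium bis(trimethylsilyl)amide, [Li+].C[Si](C)(C)[N-][Si](C)(C)C (lithium of intermediate 20 only)
Why: Kinetic α′-deprotonation at C6 with in situ silylation gives the cross-conjugated silyl dienol ether, which NBS brominates at C6 from the α face because the β face is screened by the axial C10 methyl and C4 β-methyl (α-halogenation of a silyl enol ether), giving the equatorial 6α-bromide.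

Step 10
Reactants: 22 tert-butyl 6α-bromo-7-oxolabda-8,13E-dien-15-oate
Product: 24 tert-butyl 6β,7β-epoxylabda-8,13E-dien-15-oate, via bromohydrin 23 (not isolated)
Conditions: NaBH4, CeCl3·7H2O, MeOH, −20 °C; then K2CO3, rt
Reagents that add atoms: none
Why: Luche reduction should deliver hydride 1,2 to C7 along the axial trajectory from the open α face to give the 7β-alcohol trans to bromine, and base then closes the 6β,7β-epoxide by intramolecular SN2 displacement with inversion at C6 (the classical trans-bromohydrin route to the epoxide on the more hindered face).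

Step 11
Reactants: 24 tert-butyl 6β,7β-epoxylabda-8,13E-dien-15-oate
Product: 25 tert-butyl 6β-hydroxy-7α-(3-methylbutanoyloxy)labda-8,13E-dien-15-oate
Conditions: 3-methylbutanoic acid (excess), CH2Cl2, 0 °C → rt
Reagents that add atoms: 3-methylbutanoic acid, CC(C)CC(=O)O
Why: Acid-mediated opening of the vinyl epoxide by the carboxylic acid should occur at the allylic carbon C7 with inversion from the α face, which is also the trans-diaxial (Fürst–Plattner) mode, setting the 7α-ester and the 6β-hydroxyl.

Step 12
Reactants: 25 tert-butyl 6β-hydroxy-7α-(3-methylbutanoyloxy)labda-8,13E-dien-15-oate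
Product: 26 tert-butyl 6β-acetoxy-7α-(3-methylbutanoyloxy)labda-8,13E-dien-15-oate
Conditions: Ac2O, DMAP, Et3N, CH2Cl2, 40 °C
Reagents that add atoms: acetic anhydride, CC(=O)OC(C)=O
Why: DMAP-catalysed acetylation of the axial 6β-hydroxyl needs forcing conditions because of the syn-axial C4 and C10 methyls, and migration of the trans-diaxial 7α-ester is geometrically impossible, so both stereocentres are retained.

Step 13
Reactants: 26 tert-butyl 6β-acetoxy-7α-(3-methylbutanoyloxy)labda-8,13E-dien-15-oate
Product: 27 6β-acetoxy-7α-(3-methylbutanoyloxy)labda-8,13E-dien-15-oic acid (5S,6S,7S,10S)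
Conditions: CF3CO2H, CH2Cl2, 0 °C
Reagents that add atoms: none
Why: Acidolysis of the tert-butyl ester with loss of 2-methylpropene frees the C15 acid, while the secondary acetate and isovalerate should be stable to anhydrous acid at 0 °C and no stereocentre is touched.

Compound list
1 | (R)-(−)-carvone, (5R)-2-methyl-5-(prop-1-en-2-yl)cyclohex-2-en-1-one | C1C=C(C)C(=O)C[C@@H]1C(C)=C | starting material
2 | lithium enolate of 1 (cross-conjugated, O–Li on C9) | C1C=C(C)C(O[Li])=C[C@@H]1C(C)=C | intermediate (not isolated)
3 | (5R)-2,6-dimethyl-5-(prop-1-en-2-yl)cyclohex-2-en-1-one, both C6 epimers | C1C=C(C)C(=O)C(C)[C@@H]1C(C)=C | intermediate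
4 | lithium enolate of 3 | C1C=C(C)C(O[Li])=C(C)[C@@H]1C(C)=C | intermediate (not isolated)
5 | (5S,6R)-6-(hydroxymethyl)-2,6-dimethyl-5-(prop-1-en-2-yl)cyclohex-2-en-1-one | C1C=C(C)C(=O)[C@@](C)(CO)[C@@H]1C(C)=C | intermediate
6 | (1R,6S)-1,3-dimethyl-2-oxo-6-(prop-1-en-2-yl)cyclohex-3-ene-1-carbaldehyde | C1C=C(C)C(=O)[C@@](C)(C=O)[C@@H]1C(C)=C | intermediate
7 | vinyltriphenylphosphonium bromide | C=C[P+](c1ccccc1)(c1ccccc1)c1ccccc1.[Br-] | starting material
8 | Giese adduct of 6 and 7: triphenylphosphonium bromide with C4(CH3)2–C3H2–C2H2–P on C5, formyl still on C10 | C1C=C(C)C(=O)[C@@](C)(C=O)[C@@H]1C(C)(C)CC[P+](c1ccccc1)(c1ccccc1)c1ccccc1.[Br-] | intermediate (not isolated)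
9 | ylide of 8 (C2=PPh3) | C1C=C(C)C(=O)[C@@](C)(C=O)[C@@H]1C(C)(C)CC=P(c1ccccc1)(c1ccccc1)c1ccccc1 | intermediate (not isolated)
10 | (4aS,8aS)-2,5,5,8a-tetramethyl-4a,5,6,8a-tetrahydronaphthalen-1(4H)-one | C1C=C(C)C(=O)[C@@]2(C)C=CCC(C)(C)[C@H]12 | intermediate
11 | (4aS,8aS)-2,5,5,8a-tetramethyl-4a,5,6,7,8,8a-hexahydronaphthalen-1(4H)-one | C1C=C(C)C(=O)[C@@]2(C)CCCC(C)(C)[C@H]12 | intermediate
12 | 2-(2-bromoethyl)-2-methyl-1,3-dioxolane | CC1(CCBr)OCCO1 | starting material
13 | [2-(2-methyl-1,3-dioxolan-2-yl)ethyl]magnesium bromide | CC1(CC[Mg]Br)OCCO1 | intermediate (not isolated)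
14 | 13,13-(ethylenedioxy)-14,15-dinorlabd-7-en-9-ol (5S,10S; C9 epimers) | C1C=C(C)C(O)(CCC3(C)OCCO3)[C@@]2(C)CCCC(C)(C)[C@H]12 | intermediate
15 | 13,13-(ethylenedioxy)-14,15-dinorlabd-8-en-7-one (5S,10S) | C1C(=O)C(C)=C(CCC3(C)OCCO3)[C@@]2(C)CCCC(C)(C)[C@H]12 | intermediate (not isolated)
16 | 14,15-dinorlabd-8-ene-7,13-dione (5S,10S) | C1C(=O)C(C)=C(CCC(C)=O)[C@@]2(C)CCCC(C)(C)[C@H]12 | intermediate
17 | tert-butyl (diethoxyphosphoryl)acetate | CCOP(=O)(CC(=O)OC(C)(C)C)OCC | starting material
18 | sodium salt of 17 (phosphonate carbanion) | CCOP(=O)(OCC)[CH-]C(=O)OC(C)(C)C.[Na+] | intermediate (not isolated)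
19 | tert-butyl 7-oxolabda-8,13E-dien-15-oate (5S,10S) | C1C(=O)C(C)=C(CC/C(C)=C/C(=O)OC(C)(C)C)[C@@]2(C)CCCC(C)(C)[C@H]12 | intermediate
20 | lithium 6,8-dienolate of 19 (O–Li on C7) | C1=C(O[Li])C(C)=C(CC/C(C)=C/C(=O)OC(C)(C)C)[C@@]2(C)CCCC(C)(C)[C@H]12 | intermediate (not isolated)
21 | trimethylsilyl dienol ether of 19 (C6=C7–OSiMe3, C8=C9) | C1=C(O[Si](C)(C)C)C(C)=C(CC/C(C)=C/C(=O)OC(C)(C)C)[C@@]2(C)CCCC(C)(C)[C@H]12 | intermediate (not isolated)
22 | tert-butyl 6α-bromo-7-oxolabda-8,13E-dien-15-oate | Br[C@H]1C(=O)C(C)=C(CC/C(C)=C/C(=O)OC(C)(C)C)[C@@]2(C)CCCC(C)(C)[C@H]12 | intermediate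
23 | tert-butyl 6α-bromo-7β-hydroxylabda-8,13E-dien-15-oate | Br[C@H]1[C@H](O)C(C)=C(CC/C(C)=C/C(=O)OC(C)(C)C)[C@@]2(C)CCCC(C)(C)[C@H]12 | intermediate (not isolated)
24 | tert-butyl 6β,7β-epoxylabda-8,13E-dien-15-oate | O1[C@@H]2[C@H]1C(C)=C(CC/C(C)=C/C(=O)OC(C)(C)C)[C@@]3(C)CCCC(C)(C)[C@H]23 | intermediate
25 | tert-butyl 6β-hydroxy-7α-(3-methylbutanoyloxy)labda-8,13E-dien-15-oate | O[C@@H]1[C@@H](OC(=O)CC(C)C)C(C)=C(CC/C(C)=C/C(=O)OC(C)(C)C)[C@@]2(C)CCCC(C)(C)[C@H]12 | intermediate
26 | tert-butyl 6β-acetoxy-7α-(3-methylbutanoyloxy)labda-8,13E-dien-15-oate | CC(=O)O[C@@H]1[C@@H](OC(=O)CC(C)C)C(C)=C(CC/C(C)=C/C(=O)OC(C)(C)C)[C@@]2(C)CCCC(C)(C)[C@H]12 | intermediate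
27 | 6β-acetoxy-7α-(3-methylbutanoyloxy)labda-8,13E-dien-15-oic acid (5S,6S,7S,10S) | CC(=O)O[C@@H]1[C@@H](OC(=O)CC(C)C)C(C)=C(CC/C(C)=C/C(=O)O)[C@@]2(C)CCCC(C)(C)[C@H]12 | target

Total step count: 13. Longest linear sequence: 13 steps from (R)-carvone (1); compounds 7, 12 and 17 enter directly.

Steps most likely to fail

Step 4 (new method). The α-phosphonio radical may be consumed unproductively (oligomerisation of the vinylphosphonium salt, or reduction of the acceptor outpacing radical generation), or the base stage may cleave the formyl group by retro-Claisen reaction before olefination. The fallback uses the known iron-hydride Giese/aldol radical–polar crossover annulation and sets out from 6. Fe(acac)3 and PhSiH3 with acrolein would add the C4 radical to the acrolein β-carbon and close ring A by aldol addition of the iron enolate to the C1 aldehyde, giving the ring A β-hydroxy aldehyde F1 (same two ring bonds). MsCl/Et3N followed by DBU would dehydrate it to the ring A enal F2. Stoichiometric RhCl(PPh3)3 in refluxing toluene (Tsuji–Wilkinson decarbonylation) would remove the formyl group, and the route is rejoined at 10.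

Step 10. Hydride may be delivered to the wrong face of C7, giving a cis-bromohydrin that rearranges to a ketone instead of closing. The fallback fixes the C7 oxygen by anti addition to a diene and sets out from 19. Lithium dienolate 20 would be trapped with PhNTf2 as the dienyl triflate F3, and Pd(OAc)2/PPh3 with HCO2H/Et3N would reduce it to the ring B 6,8-diene F4. NBS in aqueous 1,2-dimethoxyethane should add bromine to C6 from the α face and water to the allylic C7 from the β face, giving bromohydrin 23; K2CO3 then closes the epoxide, and the route is rejoined at 24.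

Step 12. Acyl transfer to the axial 6β-hydroxyl, which is syn-axial to two methyls, may fail, or forcing conditions may cause elimination. The fallback delivers the acetate intramolecularly and sets out from bromohydrin 23, isolated by omitting the base in step 10. Ac2O/pyridine would acetylate the unhindered 7β-hydroxyl to give the bromo acetate F5. AgO2CCH2CHMe2 in toluene at 80 °C should remove bromide with participation of the 7β-acetate, and isovalerate should open the resulting β-face acetoxonium ion at allylic C7 from the α face (Woodward–Prévost-type double inversion). This gives the 6β-acetate and 7α-isovalerate directly, and the route is rejoined at 26.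

Further compounds
F1 | step 4 | (4aS,8aR)-8-hydroxy-3,5,5,8a-tetramethyl-4-oxo-… ring A β-hydroxy aldehyde: 1-hydroxy-2-formyl derivative of 11 (labdane C1–OH, C2–CHO; epimers at C1 and C2) | C1C=C(C)C(=O)[C@@]2(C)C(O)C(C=O)CC(C)(C)[C@H]12
F2 | step 4 | ring A enal: 2-formyl derivative of 10 (labdane C1=C2–CHO) | C1C=C(C)C(=O)[C@@]2(C)C=C(C=O)CC(C)(C)[C@H]12
F3 | step 10 | tert-butyl 7-(trifluoromethylsulfonyloxy)labda-6,8,13E-trien-15-oate | C1=C(OS(=O)(=O)C(F)(F)F)C(C)=C(CC/C(C)=C/C(=O)OC(C)(C)C)[C@@]2(C)CCCC(C)(C)[C@H]12
F4 | step 10 | tert-butyl labda-6,8,13E-trien-15-oate | C1=CC(C)=C(CC/C(C)=C/C(=O)OC(C)(C)C)[C@@]2(C)CCCC(C)(C)[C@H]12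
F5 | step 12 | tert-butyl 7β-acetoxy-6α-bromolabda-8,13E-dien-15-oate | Br[C@H]1[C@H](OC(C)=O)C(C)=C(CC/C(C)=C/C(=O)OC(C)(C)C)[C@@]2(C)CCCC(C)(C)[C@H]12
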